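(The constants used here are made up; the rest is arithmetic.)

- A neighbour of midnight with 3.0 × 10⁻⁵ M of free catalyst sent me back to reckon how the recipe flasks share their 50 µM.

| flask | starting material | second substrate | free catalyst | added ligand | time | remark |
|---|---|---|---|---|---|---|
| dusk | 0.050 M (fed, over 2.0 h) | 0.100 M | 50 µM | 0.11 mM | 2.5 h | all else is in the flask from the start; the feed brings no volume worth counting |
| dawn | 0.050 M | 0.100 M | 50 µM | 0.11 mM | 2.5 h | everything together at the start |
| midnight | 0.050 M | 0.100 M (fed, over 2.0 h) | 50 µM | 0.11 mM | 2.5 h | all else is in the flask from the start; the feed brings no volume worth counting |

    starting material + free catalyst ⇌ catalyst intermediate A (K1 = 17.0 /M, k1 = 862 /M/min)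
    catalyst intermediate A → free catalyst + target (k2 = 77.1 /min)
    second substrate + free catalyst ⇌ catalyst intermediate B (K3 = 14.6 /M, k3 = 799 /M/min)
    catalyst intermediate B → free catalyst + second product (k4 = 24.0 /min)
    free catalyst + added ligand ⇌ idle complex (K5 = 7070 /M, k5 = 2020 /M/min)
    free catalyst + target → free catalyst + over-reaction product (k6 = 61.5 /M/min)

* the best flask by amount of target, in percent of the starting material charged; "all alike" if 1.5 percentage points covers them all (dusk / dawn / midnight / all alike)
* amount of target at the end, in percent of the starting material charged, dusk
* amount of target at the end, in percent of the starting material charged, dawn
* amount of target at the end, in percent of the starting material charged, midnight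

- At 77.1 /min, with the whole catalyst counted as catalyst intermediate A, the whole starting material takes 13.0 min to pass. Yet my reckoning for dawn gave a half-life of 72.2 min. The two looked incompatible.
- I followed one molecule. Once in catalyst intermediate A, it goes on with a chance of 60.3%.
- That gave 520 /M/min, the capture constant, the forward rate constant of binding times the chance of going on. The same fork gave second substrate 244 /M/min.
- For dawn I counted starting material at 50.0% of its charge and second substrate at 75.0%. My free share came to 36.9%, and my share in catalyst intermediate A to 6.23%.
- That cleared the puzzle: the short time supposed all catalyst in catalyst intermediate A, and the half-life is longer because by my count that form had 6.23% of the catalyst.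
- My pseudo-first-order constant for dawn was 0.00960 /min, and by reckoning it left 23.7% of the starting material.
- The selectivity factor, step six against capture, was 0.118, so I reckoned 68.8% target for dawn.
- For midnight I counted second substrate at 37.5% of its charge. My free share for midnight came to 43.0%, and I reckoned 71.8% target.
- For dusk, counting starting material at 25.0% of its charge, my constant was 0.00991 /min. With the late arrival I reckoned 43.4% of the starting material left in dusk, so 56.6% for target and over-reaction product together.
- The forecast named midnight, with 55% for dusk, 70% for dawn and 72% for midnight, on the ground that “Feeding the starting material delays its conversion”.
- The flasks gave 54.7% in dusk, 69.9% in dawn and 72.2% in midnight, so midnight was best. Dawn kept 21.9% of its starting material, against my 23.7%. The neighbour of midnight with 3.0 × 10⁻⁵ M of free catalyst ended with 38.0% of its catalyst free. The capture constant, with that share held over the run, gives 41.1% of the starting material left. That neighbour kept 38% of its starting material unbound.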